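## Analysis of the target

The target is a biflavanone built from two 2-arylchroman-4-ones joined through a diaryl ether. The 5-hydroxy-7-methoxychroman-4-one (benzo ring A, pyranone ring C) carries at C2 the 4'-hydroxyphenyl ring B; the oxygen on C3' of ring B is bonded to the para-phenylene ring E, which is the 2-aryl group of the 5,7-dihydroxychroman-4-one (benzo ring D, pyranone ring F, locants C2'' to C8a''). The only stereocentres are C2 and C2'', both S, each benzylic and bonded to the ring oxygen. They lie on opposite sides of the diaryl ether and cannot direct one another, so each must be set by an external chiral element, and an error at either gives a diastereomer that differs only at a remote centre and would be hard to remove. Both centres are β to a carbonyl group, and base or hot acid opens the pyranone by retro-oxa-Michael reaction to a 2'-hydroxychalcone that recloses without selectivity, so no basic step may follow the appearance of either ketone. There are four free phenols, two of them chelated to the carbonyl groups, and the phloroglucinol-type rings A and D are easily oxidised and attacked by electrophiles. The two halves differ only in the methyl group on O7, so they cannot be made in one two-directional operation and O7 and O7'' must be told apart from the start. The strategy rests on one recurring feature: in each chromanone O1, C8a, C4a and C4 form the skeleton of an ortho-quinone methide, and C2–C3 with its aryl group (ring B, then ring E) is a styrene, so each pyran ring is their [4+2] adduct once C4 carries a methoxy group as a masked carbonyl.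

## Retrosynthetic reasoning

Target 20 is traced back to its 4',7''-di-O-benzyl ether 19. The two benzyl C–O bonds are the last to be cut because hydrogenolysis is neutral, the only kind of deprotection that two base-labile flavanone centres tolerate. Benzyl on O7'' against methyl on O7 is also what distinguishes the two halves.

In 19 the C4'' carbonyl is taken back to the secondary methyl ether of 17. This is a change of oxidation state only: the ether is what the cycloaddition delivers, and the forward oxidation with a quinone in wet solvent has to pick C4''–H over C2''–H.

Ring F of 17 is cut at O1''–C2'' and C3''–C4'' (retro-[4+2]). This gives the styrene 13, which already contains the finished first flavanone, the symmetric aldehyde 14 and orthoformate 7. The aldehyde reacts through its acetal 15 and the ortho-quinone methide 16. Both ring bonds and C2'' arise in one step from simple aromatic pieces, and the symmetry of 14 removes any regiochemical question. The forward reaction must set C2'' by catalyst control alone.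

The C4 ketone of 13 is taken back to the methyl ether of 11. This oxidation is placed before the second cycloaddition and not at the end, for two reasons. In 11 ring A is a free phloroglucinol-type arene, about as nucleophilic as the styrene, and its C4 ether can ionise in acid. As the chelated ketone 13, ring A is deactivated and nothing can ionise.

The vinyl group of 11 is cut back to the aryl bromide of 10. A bromide is inert in the first cycloaddition, so the two styrenes are revealed one at a time, as the unequal halves demand. The coupling is done on the flavan and not on a flavanone because it needs base.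

Ring C of 10 is cut at O1–C2 and C3–C4. This is the key disconnection and leads to aldehyde 2, styrene 6 and orthoformate 7. The aldehyde reacts through acetal 8 and ortho-quinone methide 9. The cut is made here because it is the only one that forms the ring and C2 together without a carbonyl β to the new centre. The forward reaction must be enantioselective at C2 and must win over Friedel–Crafts reactions of the electron-rich arenes.

Styrene 6 comes from aldehyde 5 by C=C formation (Wittig). Compound 5 is cut at the O–C bond to ring E (Chan–Lam), so that commercial 3 supplies ring B with O4' already benzylated and 4 supplies ring E with its bromide.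

Aldehydes 2 and 14 both come from 1 by alkylation of the hydroxyl para to the formyl group, which is the only one not tied up in a hydrogen bond.

## Alternatives that were turned down

Alternative 1: Both pyranones are cut at O1–C2 and O1''–C2'' after a hydroxyl has been added at C3 and C3''. This leads to the acetal-protected bis(chalcone epoxide) A1, to be made by two aldol condensations and a twofold catalytic asymmetric epoxidation. In the forward key step acid frees the ortho phenols and each opens its epoxide at the benzylic carbon with inversion, closing both rings to the bis-trans-dihydroflavonol A2.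
- For it: asymmetric chalcone epoxidation is established, the opening is stereospecific, and both rings close in one operation. On precedent for the stereo-defining step it is stronger than the chosen route.
- Against it: the two C3 hydroxyls are added only to be removed. Reductive deoxygenation next to the ketone passes through a C3 enolate or radical that can expel O1 and open the ring to the chalcone, which destroys the centre the epoxide was meant to relay. The epoxide at ring E has only a para-aryloxy group to favour benzylic attack, so 5-exo closure to aurone-type products can compete, and the para-alkoxy epoxide at ring B can open by ionisation with loss of configuration.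
- Step economy: the unequal halves demand two different acetophenones condensed in sequence, and the sequence is several steps longer than the route through 10 and 17.
- What the chosen strategy offers instead: C2 is set directly, no carbonyl is present while base is used, and there is no redox detour.

Alternative 2: Ring D is cut at C4a''–C5'' and built last. The precursor is the (S)-2-aryl-2,3-dihydropyran-4-one A3, which carries a dioxinone on a methylene tether at the future C8a'' and the finished first flavanone on ring E. On heating, cycloreversion of the dioxinone gives an acylketene, the pyranone α-carbon attacks it, and enolisation gives the aromatic ring of the 4'-O-benzyl target A4.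
- For it: ring D appears with both hydroxyls free, and C2'' could come from an established catalytic asymmetric hetero-Diels–Alder reaction of the ring E aldehyde with a siloxy diene. That is a stronger precedent than the chosen key step has.
- Against it: it solves only one half, so the first flavanone still needs its own method. The tether must be installed with strong base on a dihydropyranone that opens by β-elimination. The thermolysis must make a weakly nucleophilic vinylogous ester carbon acylate in preference to the free phenol of ring A, above 100 °C, with a ring-opening-prone centre in the molecule.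
- Step economy and comparison: it is clearly longer. The chosen strategy uses one and the same ring-forming event for both halves, starting from two benzaldehydes.

Alternative 3: Both pyranones are cut at C3=C4 and C3''=C4'' of their silyl enol ethers. The precursor is the bis(diene) A5, with two branched 1-arylallyl aryl ethers and two ortho α-silyloxyvinyl groups. A ruthenium alkylidene metathesis catalyst would close both rings to the bis(4-silyloxy-2H-chromene) A6.
- For it: enol ether ring-closing metathesis is a known reaction type, both rings close at once, and the centres would come from asymmetric allylic etherification. On precedent it is stronger.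
- Against it: the etherification needs hindered, chelated 2-acylphenols as nucleophiles. Making the silyl enol ethers needs base next to a doubly activated C2–H, where Wittig-type rearrangement threatens. A 2-aryl-2H-chromene can lose its configuration by reversible electrocyclic ring opening. Ring A arrives as a 5,7-dimethyl ether, so a selective demethylation at O5 must be added, and the sequence is the longest of the four.
- What the chosen strategy offers instead: the stereocentre is made in the same step as the ring, C2 never sits in an easily opened chromene, and the route is much shorter.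

Key step: step 4

Remarks on the chemistry:
- Compounds 1, 3, 4 and 7 are taken as commercial.
- Cycloadducts 10 and 17 are drawn as the 2,4-cis isomers expected from an endo-type approach; a 2,4-trans epimer would be carried on in the same way, since C4 and C4'' become carbonyl carbons.
- The catalyst enantiomer is the one that leads to O–C bonding on the Si face of the styrene α-carbon, to be identified in a first screen.

## Route

Step 1
Reactants: 1 2,4,6-trihydroxybenzaldehyde
Product: 2 2,6-dihydroxy-4-methoxybenzaldehyde
Conditions: MeI (1.05 equiv), KHCO3 (1.1 equiv), DMF, 40 °C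
Reagents that add atoms: methyl iodide, CI
Why: The 4-hydroxyl is the most acidic and the only one not hydrogen-bonded to the formyl group, so a weak base ionises it selectively and Williamson methylation with one equivalent of methyl iodide should stop at 2.

Step 2
Reactants: 3 4-(benzyloxy)-3-hydroxybenzaldehyde; 4 4-bromophenylboronic acid
Product: 5 4-(benzyloxy)-3-(4-bromophenoxy)benzaldehyde
Conditions: Cu(OAc)2 (2 equiv), pyridine, 4 Å MS, CH2Cl2, air, 25 °C
Reagents that add atoms: none
Why: Chan–Lam coupling, the Cu(OAc)2-mediated oxidative O-arylation of a phenol by an arylboronic acid at room temperature. The aldehyde, the benzyl ether and the aryl bromide are inert, so the bromide is kept as the handle for the second vinyl group.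

Step 3
Reactants: 5 4-(benzyloxy)-3-(4-bromophenoxy)benzaldehyde
Product: 6 1-(benzyloxy)-2-(4-bromophenoxy)-4-vinylbenzene
Conditions: Ph3PCH3Br, KOtBu, THF, 0 °C to 25 °C
Reagents that add atoms: methyltriphenylphosphonium bromide, C[P+](c1ccccc1)(c1ccccc1)c1ccccc1.[Br-]
Why: Wittig methylenation of a non-enolisable aryl aldehyde. The potassium alkoxide base avoids halogen–metal exchange at the aryl bromide.

Step 4
Reactants: 2 2,6-dihydroxy-4-methoxybenzaldehyde; 6 1-(benzyloxy)-2-(4-bromophenoxy)-4-vinylbenzene; 7 trimethyl orthoformate
Product: 10 (2S,4S)-2-[4-(benzyloxy)-3-(4-bromophenoxy)phenyl]-4,7-dimethoxychroman-5-ol, via dimethyl acetal 8 (not isolated), via methoxy ortho-quinone methide 9 (not isolated)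
Conditions: chiral IDPi Brønsted acid (BINOL-derived N-triflyl imidodiphosphorimidate, 5 mol%), 7 (3 equiv), 6 (1.5 equiv), CH2Cl2, −40 °C to −20 °C
Reagents that add atoms: none
Why: Proposed new method: acid-mediated exchange with 7 turns aldehyde 2 into acetal 8, which loses methanol to the 4-methoxy ortho-quinone methide 9; this reacts as its O-protonated form, an aryl oxocarbenium ion paired with the chiral imidodiphosphorimidate anion. The terminal carbon of styrene 6 attacks the methide carbon (C3–C4) and the phenolic oxygen then closes on the developing benzylic cation (O1–C2), so ring C is closed by an asynchronous inverse-electron-demand hetero-[4+2] cycloaddition. The closest known reactions are the Sc(OTf)3-promoted three-component synthesis of 4-alkoxychromans from salicylaldehydes, orthoformates and alkenes, and chiral phosphoric and imidodiphosphoric acid catalysed [4+2] cycloadditions of ortho-quinone methides; the enantioselective intermolecular form with a simple styrene is what is new. C2 is set by the chiral counteranion, which must leave the Si face of the styrene α-carbon open to the phenolic oxygen to give 2S. C4 is set relative to C2 by the endo-type approach that places aryl and methoxy cis (4S), and its configuration does not matter because it is oxidised in step 6. Regiochemistry follows from polarity, the nucleophilic styrene terminus bonding to the electrophilic methide carbon while the para-benzyloxy group stabilises the benzylic cation, and the symmetry of 2 gives the 5-hydroxy-7-methoxy pattern whichever hydroxyl reacts. The chemoselectivity needed is styrene capture ahead of Friedel–Crafts attack by the electron-rich ring positions of 8 or 10 and ahead of styrene oligomerisation; excess 6, low temperature, slow generation of the cation and the confined catalyst pocket are meant to secure it.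

Step 5
Reactants: 10 (2S,4S)-2-[4-(benzyloxy)-3-(4-bromophenoxy)phenyl]-4,7-dimethoxychroman-5-ol
Product: 11 (2S,4S)-2-[4-(benzyloxy)-3-(4-vinylphenoxy)phenyl]-4,7-dimethoxychroman-5-ol
Conditions: vinylboronic acid pinacol ester, Pd(dppf)Cl2 (5 mol%), K2CO3, 1,4-dioxane/H2O, 80 °C
Reagents that add atoms: vinylboronic acid pinacol ester, C=CB1OC(C)(C)C(C)(C)O1
Why: Suzuki–Miyaura coupling of the aryl bromide with a vinylboronate. It is run on the flavan, whose C2 has no neighbouring carbonyl and is inert to aqueous carbonate; the free phenol and the benzylic methyl ether also tolerate the conditions.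

Step 6
Reactants: 11 (2S,4S)-2-[4-(benzyloxy)-3-(4-vinylphenoxy)phenyl]-4,7-dimethoxychroman-5-ol
Product: 13 (2S)-2-[4-(benzyloxy)-3-(4-vinylphenoxy)phenyl]-5-hydroxy-7-methoxychroman-4-one, via methyl hemiketal 12 (not isolated)
Conditions: DDQ (1.2 equiv), CH2Cl2/H2O (10:1), 0 °C
Reagents that add atoms: water, O
Why: Benzylic ether oxidation: DDQ abstracts hydride from C4, which is activated by the trioxygenated ring A and by its own methoxy group; water adds to the oxocarbenium ion and hemiketal 12 loses methanol. C2–H is less hydridic (DDQ is known to attack C4 of protected flavan-3-ols), so C2 is untouched. The chelated ketone now deactivates ring A for step 8.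

Step 7
Reactants: 1 2,4,6-trihydroxybenzaldehyde
Product: 14 4-(benzyloxy)-2,6-dihydroxybenzaldehyde
Conditions: BnBr (1.05 equiv), KHCO3 (1.1 equiv), DMF, 40 °C
Reagents that add atoms: benzyl bromide, BrCc1ccccc1
Why: The same selective Williamson alkylation of the non-chelated 4-hydroxyl as in step 1, now with benzyl bromide, so that O7'' can be freed at the end while O7 stays methylated.

Step 8
Reactants: 13 (2S)-2-[4-(benzyloxy)-3-(4-vinylphenoxy)phenyl]-5-hydroxy-7-methoxychroman-4-one; 14 4-(benzyloxy)-2,6-dihydroxybenzaldehyde; 7 trimethyl orthoformate
Product: 17 (2S)-2-{4-(benzyloxy)-3-[4-((2S,4S)-7-(benzyloxy)-5-hydroxy-4-methoxychroman-2-yl)phenoxy]phenyl}-5-hydroxy-7-methoxychroman-4-one, via benzyloxy dimethyl acetal 15 (not isolated), via benzyloxy ortho-quinone methide 16 (not isolated)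
Conditions: same chiral IDPi Brønsted acid (5–10 mol%), 7 (3 equiv), 14 (1.2 equiv, added slowly), CH2Cl2, −40 °C to −20 °C
Reagents that add atoms: none
Why: Proposed new method: as in step 4, acetal 15 loses methanol to 16, whose O-protonated form, paired with the chiral anion, undergoes asynchronous inverse-demand [4+2] cycloaddition with the para-aryloxystyrene of 13 and closes ring F; the closest known reactions are the Sc(OTf)3-promoted three-component 4-alkoxychroman synthesis and chiral phosphoric acid catalysed ortho-quinone methide cycloadditions. C2'' is set by the catalyst alone (Si-face O–C bonding), since C2 is too remote to bias it, and C4'' (drawn cis) is removed in step 9. Ring A of 13 should not compete as a nucleophile because its chelated ketone deactivates C6 and C8, and the flavanone has no ionisable C4 ether.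

Step 9
Reactants: 17 (2S)-2-{4-(benzyloxy)-3-[4-((2S,4S)-7-(benzyloxy)-5-hydroxy-4-methoxychroman-2-yl)phenoxy]phenyl}-5-hydroxy-7-methoxychroman-4-one
Product: 19 (2S)-2-{4-(benzyloxy)-3-[4-((2S)-7-(benzyloxy)-5-hydroxy-4-oxochroman-2-yl)phenoxy]phenyl}-5-hydroxy-7-methoxychroman-4-one, via second methyl hemiketal 18 (not isolated)
Conditions: DDQ (1.2 equiv), CH2Cl2/H2O (10:1), 0 °C
Reagents that add atoms: water, O
Why: As in step 6, DDQ abstracts hydride at the doubly activated C4'', water adds, and hemiketal 18 loses methanol. The existing flavanone, the benzyl ethers and both C2 centres should be unaffected at 0 °C with a small excess of oxidant.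

Step 10
Reactants: 19 (2S)-2-{4-(benzyloxy)-3-[4-((2S)-7-(benzyloxy)-5-hydroxy-4-oxochroman-2-yl)phenoxy]phenyl}-5-hydroxy-7-methoxychroman-4-one
Product: 20 7-O-methyltetrahydroochnaflavone
Conditions: H2 (1 atm), 10% Pd/C, EtOAc/THF, 25 °C
Reagents that add atoms: none
Why: Hydrogenolysis of the two aryl benzyl ethers under neutral conditions. The chelated aryl ketones and the cyclic benzylic C2–O1 bonds react much more slowly, and no base is present to open the pyranones, so both S centres are kept.

## Compound list

1 | 2,4,6-trihydroxybenzaldehyde | O=Cc1c(O)cc(O)cc1O | starting material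
2 | 2,6-dihydroxy-4-methoxybenzaldehyde | COc1cc(O)c(C=O)c(O)c1 | intermediate
3 | 4-(benzyloxy)-3-hydroxybenzaldehyde | O=Cc1ccc(OCc2ccccc2)c(O)c1 | starting material
4 | 4-bromophenylboronic acid | OB(O)c1ccc(Br)cc1 | starting material
5 | 4-(benzyloxy)-3-(4-bromophenoxy)benzaldehyde | O=Cc1ccc(OCc2ccccc2)c(Oc2ccc(Br)cc2)c1 | intermediate
6 | 1-(benzyloxy)-2-(4-bromophenoxy)-4-vinylbenzene | C=Cc1ccc(OCc2ccccc2)c(Oc2ccc(Br)cc2)c1 | intermediate
7 | trimethyl orthoformate | COC(OC)OC | starting material
8 | 2-(dimethoxymethyl)-5-methoxybenzene-1,3-diol (dimethyl acetal of 2, formed in the flask in step 4) | COc1cc(O)c(C(OC)OC)c(O)c1 | intermediate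
9 | 3-hydroxy-5-methoxy-2-(methoxymethylidene)cyclohexa-3,5-dien-1-one (ortho-quinone methide, reacts as its O-protonated form, exocyclic geometry not defined, formed in the flask in step 4) | COC=C1C(=O)C=C(OC)C=C1O | intermediate
10 | (2S,4S)-2-[4-(benzyloxy)-3-(4-bromophenoxy)phenyl]-4,7-dimethoxychroman-5-ol (cis-4-methoxyflavan) | COc1cc(O)c2c(c1)O[C@H](c1ccc(OCc3ccccc3)c(Oc3ccc(Br)cc3)c1)C[C@@H]2OC | intermediate
11 | (2S,4S)-2-[4-(benzyloxy)-3-(4-vinylphenoxy)phenyl]-4,7-dimethoxychroman-5-ol | COc1cc(O)c2c(c1)O[C@H](c1ccc(OCc3ccccc3)c(Oc3ccc(C=C)cc3)c1)C[C@@H]2OC | intermediate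
12 | (2S)-2-[4-(benzyloxy)-3-(4-vinylphenoxy)phenyl]-4,7-dimethoxychroman-4,5-diol (methyl hemiketal, C4 not defined, formed in the flask in step 6) | COc1cc(O)c2c(c1)O[C@H](c1ccc(OCc3ccccc3)c(Oc3ccc(C=C)cc3)c1)CC2(O)OC | intermediate
13 | (2S)-2-[4-(benzyloxy)-3-(4-vinylphenoxy)phenyl]-5-hydroxy-7-methoxychroman-4-one | COc1cc(O)c2c(c1)O[C@H](c1ccc(OCc3ccccc3)c(Oc3ccc(C=C)cc3)c1)CC2=O | intermediate
14 | 4-(benzyloxy)-2,6-dihydroxybenzaldehyde | O=Cc1c(O)cc(OCc2ccccc2)cc1O | intermediate
15 | 5-(benzyloxy)-2-(dimethoxymethyl)benzene-1,3-diol (dimethyl acetal of 14, formed in the flask in step 8) | COC(OC)c1c(O)cc(OCc2ccccc2)cc1O | intermediate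
16 | 5-(benzyloxy)-3-hydroxy-2-(methoxymethylidene)cyclohexa-3,5-dien-1-one (ortho-quinone methide, reacts as its O-protonated form, exocyclic geometry not defined, formed in the flask in step 8) | COC=C1C(=O)C=C(OCc2ccccc2)C=C1O | intermediate
17 | (2S)-2-{4-(benzyloxy)-3-[4-((2S,4S)-7-(benzyloxy)-5-hydroxy-4-methoxychroman-2-yl)phenoxy]phenyl}-5-hydroxy-7-methoxychroman-4-one | COc1cc(O)c2c(c1)O[C@H](c1ccc(OCc3ccccc3)c(Oc3ccc([C@@H]4C[C@H](OC)c5c(O)cc(OCc6ccccc6)cc5O4)cc3)c1)CC2=O | intermediate
18 | (2S)-2-{4-(benzyloxy)-3-[4-((2S)-7-(benzyloxy)-4,5-dihydroxy-4-methoxychroman-2-yl)phenoxy]phenyl}-5-hydroxy-7-methoxychroman-4-one (methyl hemiketal, C4'' not defined, formed in the flask in step 9) | COc1cc(O)c2c(c1)O[C@H](c1ccc(OCc3ccccc3)c(Oc3ccc([C@@H]4CC(O)(OC)c5c(O)cc(OCc6ccccc6)cc5O4)cc3)c1)CC2=O | intermediate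
19 | (2S)-2-{4-(benzyloxy)-3-[4-((2S)-7-(benzyloxy)-5-hydroxy-4-oxochroman-2-yl)phenoxy]phenyl}-5-hydroxy-7-methoxychroman-4-one (4',7''-di-O-benzyl target) | COc1cc(O)c2c(c1)O[C@H](c1ccc(OCc3ccccc3)c(Oc3ccc([C@@H]4CC(=O)c5c(O)cc(OCc6ccccc6)cc5O4)cc3)c1)CC2=O | intermediate
20 | 7-O-methyltetrahydroochnaflavone, (2S)-5-hydroxy-2-{4-hydroxy-3-[4-((2S)-5,7-dihydroxy-4-oxochroman-2-yl)phenoxy]phenyl}-7-methoxychroman-4-one | COc1cc(O)c2c(c1)O[C@H](c1ccc(O)c(Oc3ccc([C@@H]4CC(=O)c5c(O)cc(O)cc5O4)cc3)c1)CC2=O | target

## Step count and risk

Total: 10 steps. Longest linear sequence: 8 steps (steps 2, 3, 4, 5, 6, 8, 9, 10).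

**Step 4 (key step, new method).** Three things may go wrong.
- Facial selectivity at the styrene α-carbon may be poor, because a flat, weakly binding styrene has to be oriented by the counteranion alone.
- Friedel–Crafts alkylation of the free ring positions of acetal 8 or of product 10 by the oxocarbenium ion may compete with cycloaddition.
- The strong acid may oligomerise the electron-rich styrene.

Fallback with known chemistry: 2, 6 and 7 are combined under Sc(OTf)3 in CH2Cl2, the established racemic three-component chroman synthesis. This should give 10 together with its mirror image, the (2R,4R)-flavan F1. The two are separated by preparative chromatography on a chiral stationary phase, and the route is rejoined at 10.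

**Step 8 (new method).** Selectivity at C2'' may be insufficient. Because C2 is already fixed, the minor sense of addition gives a diastereomer, not an enantiomer, and it differs only at remote centres. Overreaction of the nucleophilic ring D of 17 with excess oxocarbenium ion is the second concern.

Fallback with known chemistry: 13, 14 and 7 are combined under Sc(OTf)3. This should give 17 together with its diastereomer, the (2''R,4''R)-cycloadduct F2. The pair is resolved by preparative chromatography on a chiral stationary phase, and the route continues from 17.

**Step 6.** Hydride abstraction may occur at C2–H, which is benzylic and para to the benzyloxy group, instead of at C4–H. Over-oxidation towards the flavone and attack of the oxidant on the vinyl group are further possibilities. Step 9 is the same reaction on 17 and shares the risk.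

Fallback: from 11, mild aqueous acid (PPTS, acetone/H2O, 40 °C) exchanges the ionisable C4 methoxy group for hydroxyl and gives the flavan-4-ol F3. Activated MnO2 in CH2Cl2 then oxidises the benzylic alcohol and the route is rejoined at 13.

**Step 10.** Over-reduction is the danger: hydrogenolytic opening of the benzylic C2–O1 and C2''–O1'' bonds to dihydrochalcones, or reduction of the aryl ketones.

Fallback: from 19, Lewis-acid debenzylation with BCl3 and pentamethylbenzene as cation scavenger in CH2Cl2 at −78 °C leads directly to 20 without any reductant (no new compound, F0).

**Step 1 (and step 7, same type).** Over-alkylation at the chelated hydroxyls, or C-alkylation of the phloroglucinol ring, would lower selectivity.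

Fallback: from 1, Mitsunobu etherification with methanol (PPh3, DIAD, THF, 0 °C) engages only the most acidic, non-chelated hydroxyl and returns to 2 (no new compound, F0).

**Step 2.** Conversion may be low, through protodeboronation or homocoupling of 4 and sluggish arylation of the ortho-alkoxy phenol.

Fallback: from 3, Ullmann-type coupling with 1-bromo-4-iodobenzene (CuI, N,N-dimethylglycine, Cs2CO3, 1,4-dioxane, 90 °C), which reacts at the iodide only, returns to 5 (no new compound, F0).

## Further compounds

F1 | step 4 | (2R,4R)-2-[4-(benzyloxy)-3-(4-bromophenoxy)phenyl]-4,7-dimethoxychroman-5-ol (enantiomer of 10) | COc1cc(O)c2c(c1)O[C@@H](c1ccc(OCc3ccccc3)c(Oc3ccc(Br)cc3)c1)C[C@H]2OC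
F2 | step 8 | (2S)-2-{4-(benzyloxy)-3-[4-((2R,4R)-7-(benzyloxy)-5-hydroxy-4-methoxychroman-2-yl)phenoxy]phenyl}-5-hydroxy-7-methoxychroman-4-one (diastereomer of 17) | COc1cc(O)c2c(c1)O[C@H](c1ccc(OCc3ccccc3)c(Oc3ccc([C@H]4C[C@@H](OC)c5c(O)cc(OCc6ccccc6)cc5O4)cc3)c1)CC2=O
F3 | step 6 | (2S)-2-[4-(benzyloxy)-3-(4-vinylphenoxy)phenyl]-7-methoxychroman-4,5-diol (C4 not defined) | COc1cc(O)c2c(c1)O[C@H](c1ccc(OCc3ccccc3)c(Oc3ccc(C=C)cc3)c1)CC2O
F0 | step 10 | none | none
F0 | step 1 | none | none
F0 | step 2 | none | none
A1 | alternative 1 | methoxymethyl-protected bis(chalcone epoxide), (αR,βS) at both epoxides | COCOc1cc(OC)cc(OCOC)c1C(=O)[C@@H]1O[C@H]1c1ccc(OCOC)c(Oc2ccc([C@@H]3O[C@H]3C(=O)c3c(OCOC)cc(OCOC)cc3OCOC)cc2)c1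
A2 | alternative 1 | 3,3''-dihydroxy target (bis-trans-dihydroflavonol, 2R,3R in both units) | COc1cc(O)c2c(c1)O[C@H](c1ccc(O)c(Oc3ccc([C@@H]4[C@@H](O)C(=O)c5c(O)cc(O)cc5O4)cc3)c1)[C@@H](O)C2=O
A3 | alternative 2 | (2S)-2-{4-(benzyloxy)-3-[4-((2S)-6-[(2,2-dimethyl-4-oxo-4H-1,3-dioxin-6-yl)methyl]-4-oxo-3,4-dihydro-2H-pyran-2-yl)phenoxy]phenyl}-5-hydroxy-7-methoxychroman-4-one | COc1cc(O)c2c(c1)O[C@H](c1ccc(OCc3ccccc3)c(Oc3ccc([C@@H]4CC(=O)C=C(CC5=CC(=O)OC(C)(C)O5)O4)cc3)c1)CC2=O
A4 | alternative 2 | 4'-O-benzyl target | COc1cc(O)c2c(c1)O[C@H](c1ccc(OCc3ccccc3)c(Oc3ccc([C@@H]4CC(=O)c5c(O)cc(O)cc5O4)cc3)c1)CC2=O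
A5 | alternative 3 | bis(diene) with two (S)-1-arylallyl aryl ethers and two ortho α-(tert-butyldimethylsilyloxy)vinyl groups | COc1cc(OC)c(C(=C)O[Si](C)(C)C(C)(C)C)c(c1)O[C@H](c1ccc(OCc2ccccc2)c(Oc2ccc([C@H](C=C)Oc3cc(OCc4ccccc4)cc(OCc4ccccc4)c3C(=C)O[Si](C)(C)C(C)(C)C)cc2)c1)C=C
A6 | alternative 3 | bis(4-silyloxy-2H-chromene), silyl enol ether of the protected biflavanone | COc1cc(OC)c2c(c1)O[C@H](c1ccc(OCc3ccccc3)c(Oc3ccc([C@@H]4C=C(O[Si](C)(C)C(C)(C)C)c5c(OCc6ccccc6)cc(OCc6ccccc6)cc5O4)cc3)c1)C=C2O[Si](C)(C)C(C)(C)C
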